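**Plan**

1. Locants: seven-membered ring C1, C5, C6, C7, C8, C9, C10 (C1 carries the side chain, C5 the vinylic methyl, C10 the secondary methyl, C7/C8 are the ring fusion, O on C8); lactone C11, C12(=O), C13(=CH2); side chain C2(O-angeloyl)–C3–C4(OAc). Retrosynthetic cuts, in order: C6–C7 (Heck ring closure) → butenolide C7=C11 and C8–O (olefination/lactonisation, α-oxygenation of an aldehyde) → the two esters → C6–I and C5=C6 (iododesilylation, silicon-tethered ring-closing metathesis) → C1–C2 (aldol).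
2. Forward: the aldol joins the chain at C1–C2; a temporary six-membered oxasilacycle (O on C2–Si–C6=C5–C1–C2) fixes the Z-iodoalkene and is taken out again; the esters go on, the butenolide ring is built, and the seven-membered carbocycle is closed last.
3. Enabling feature: the skipped diene C5(Me)=C6H–C7H–C11(=C13H2), which runs from the cycloheptene into the exo-methylene of the cis-fused five-membered lactone, is the product pattern of a Heck insertion at C7 of an α-methyl butenolide followed by loss of a C13 hydrogen; the only other β-hydrogen (H7) is held anti to palladium in the lactone ring.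
4. Stereochemistry: C10 from (R)-citronellic acid; C1 and C2 from an oxazolidinone syn-aldol; C8 from L-proline-catalysed α-aminoxylation; C7 from C8 through the tether-enforced cis ring fusion; angelate geometry from angelic acid.

Key step: step 14

Remark: compounds 1, 2 and 5 are taken as commercial; the locants above are used throughout.

**Step 1**
Reactants: 1 (R)-citronellic acid; 2 (R)-4-benzyl-1,3-oxazolidin-2-one
Product: 4 (4R)-4-benzyl-3-[(3R)-3,7-dimethyloct-6-enoyl]-1,3-oxazolidin-2-one, via mixed pivalic anhydride 3 (not isolated)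
Conditions: PivCl, Et3N, THF, −20 °C; then 2, LiCl, −20 → 25 °C
Reagents that add atoms: none
Why: Mixed-anhydride N-acylation of the oxazolidinone (LiCl/Et3N activation) is the standard way to load an Evans auxiliary and touches neither C10 nor the trisubstituted alkene.

**Step 2**
Reactants: 4 (4R)-4-benzyl-3-[(3R)-3,7-dimethyloct-6-enoyl]-1,3-oxazolidin-2-one; 5 3-[(tert-butyldimethylsilyl)oxy]propanal
Product: 7 (4R)-4-benzyl-3-[(2R,3S)-5-[(tert-butyldimethylsilyl)oxy]-3-hydroxy-2-[(2R)-6-methylhept-5-en-2-yl]pentanoyl]-1,3-oxazolidin-2-one, via dibutylboron Z-enolate 6 (not isolated)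
Conditions: Bu2BOTf, i-Pr2NEt, CH2Cl2, −78 → 0 °C; then 5, −78 → 0 °C; pH 7 buffer, MeOH, H2O2
Reagents that add atoms: none
Why: Evans syn-aldol reaction, in which the boron Z-enolate reacts through a closed chair transition state with the benzyl group shielding one enolate face, so that C1 (2R) and C2 (3S) are set together under auxiliary control with little influence from the remote C10 centre.

**Step 3**
Reactants: 7 the syn-aldol imide
Product: 8 (2R,3S)-5-[(tert-butyldimethylsilyl)oxy]-3-hydroxy-N-methoxy-N-methyl-2-[(2R)-6-methylhept-5-en-2-yl]pentanamide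
Conditions: MeNH(OMe)·HCl, AlMe3, CH2Cl2/THF, −20 → 0 °C; Rochelle salt work-up
Reagents that add atoms: N,O-dimethylhydroxylamine hydrochloride, CNOC.Cl
Why: Aluminium-amide transamination of a β-hydroxy imide to the Weinreb amide, assisted by the aluminium alkoxide of the free C2 hydroxyl, releases the auxiliary without epimerising C1.

**Step 4**
Reactants: 8 the Weinreb amide
Product: 9 (3R,4S)-6-[(tert-butyldimethylsilyl)oxy]-4-hydroxy-3-[(2R)-6-methylhept-5-en-2-yl]hexan-2-one
Conditions: MeMgBr (3 equiv), THF, 0 °C; aq NH4Cl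
Reagents that add atoms: methylmagnesium bromide, C[Mg]Br
Why: Weinreb ketone synthesis, in which the chelated tetrahedral magnesium adduct prevents over-addition and the extra Grignard reagent only deprotonates the C2 hydroxyl, gives the methyl ketone that carries C5 and its methyl group.

**Step 5**
Reactants: 9 the β-hydroxy methyl ketone
Product: 10 (3R,4S)-6-[(tert-butyldimethylsilyl)oxy]-4-{[dimethyl(vinyl)silyl]oxy}-3-[(2R)-6-methylhept-5-en-2-yl]hexan-2-one
Conditions: ClSiMe2(CH=CH2), imidazole, CH2Cl2, 0 °C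
Reagents that add atoms: chloro(dimethyl)vinylsilane, C=C[Si](C)(C)Cl
Why: Silylation of the secondary alcohol with a chlorosilane and imidazole installs the temporary vinylsilicon tether whose inner vinyl carbon will become C6.

**Step 6**
Reactants: 10 the vinylsilyl ether ketone
Product: 11 tert-butyl({(3S,4S,5R)-3-{[dimethyl(vinyl)silyl]oxy}-5,9-dimethyl-4-(prop-1-en-2-yl)dec-8-en-1-yl}oxy)dimethylsilane
Conditions: Cp2TiMe2, toluene, 70 °C, dark
Reagents that add atoms: dimethyltitanocene Cp2TiMe2, [Ti+4].[CH3-].[CH3-].c1cc[cH-]c1.c1cc[cH-]c1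
Why: Petasis methylenation (Cp2Ti=CH2 formed by thermolysis) turns the hindered, enolisable methyl ketone into the isopropenyl group under non-basic conditions, so C1 is not epimerised and the β-silyloxy group is not eliminated.

**Step 7**
Reactants: 11 the isopropenyl vinylsilyl ether
Product: 12 (5S,6S)-6-{2-[(tert-butyldimethylsilyl)oxy]ethyl}-2,2,4-trimethyl-5-[(2R)-6-methylhept-5-en-2-yl]-5,6-dihydro-2H-1,2-oxasiline
Conditions: Mo(CHCMe2Ph)(N-2,6-i-Pr2C6H3)[OCMe(CF3)2]2 (8 mol %), C6H6, 25 °C, 0.02 M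
Reagents that add atoms: none
Why: Silicon-tethered ring-closing metathesis between the vinylsilane and the 1,1-disubstituted alkene gives a six-membered oxasilacycle that can only hold a cis ring alkene, which places silicon (the future iodine) cis to C1 on C5=C6, while the remote trisubstituted prenyl alkene is a poor metathesis partner.

**Step 8**
Reactants: 12 the cyclic alkenylsiloxane
Product: 14 (3S,4S,5R)-4-[(1Z)-1-iodoprop-1-en-2-yl]-5,9-dimethyldec-8-ene-1,3-diol, via silyl ether iodide 13 (not isolated)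
Conditions: NIS, 2,6-lutidine, (CF3)2CHOH, 0 °C; then HF·pyridine, THF/pyridine, 0 → 25 °C
Reagents that add atoms: N-iodosuccinimide, O=C1CCC(=O)N1I
Why: Electrophilic ipso-iododesilylation of the alkenylsilane (β-silyl cation, retention of geometry) gives the Z-alkenyl iodide, and fluoride then strips the residual silyl group from the C2 oxygen and the silyl ether from the C4 oxygen in the same flask.

**Step 9**
Reactants: 14 the iodo diol
Product: 15 (3S,4S,5R)-3-hydroxy-4-[(1Z)-1-iodoprop-1-en-2-yl]-5,9-dimethyldec-8-en-1-yl acetate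
Conditions: AcCl (1.05 equiv), 2,4,6-collidine, CH2Cl2, −78 °C
Reagents that add atoms: acetyl chloride, CC(=O)Cl
Why: Selective acetylation at low temperature acylates the unhindered primary C4 hydroxyl and leaves the hindered secondary C2 hydroxyl free.

**Step 10**
Reactants: 15 the primary acetate
Product: 16 (3S,4S,5R)-1-acetoxy-4-[(1Z)-1-iodoprop-1-en-2-yl]-5,9-dimethyldec-8-en-3-yl (2Z)-2-methylbut-2-enoate
Conditions: angelic acid, 2,4,6-Cl3C6H2COCl, Et3N, toluene, 25 °C; then 15, 75 °C
Reagents that add atoms: angelic acid, C/C=C(/C)C(=O)O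
Why: Yamaguchi-type mixed-anhydride esterification, run without a nucleophilic catalyst so that the angelate does not isomerise to the tiglate, acylates the hindered C2 hydroxyl.

**Step 11**
Reactants: 16 the angelate acetate
Product: 18 (3S,4S,5R)-1-acetoxy-4-[(1Z)-1-iodoprop-1-en-2-yl]-5-methyl-8-oxooctan-3-yl (2Z)-2-methylbut-2-enoate, via prenyl diol 17 (not isolated)
Conditions: OsO4 (2 mol %), NaIO4, 2,6-lutidine, dioxane/H2O (3:1), 25 °C
Reagents that add atoms: sodium periodate, [Na+].[O-][I](=O)(=O)=O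
Why: Johnson–Lemieux oxidation, in which OsO4 dihydroxylates the electron-rich trisubstituted prenyl alkene faster than the iodine-deactivated alkenyl iodide or the conjugated angelate and periodate cleaves the diol, gives the C7 aldehyde.

**Step 12**
Reactants: 18 the C7 aldehyde
Product: 20 ethyl (2Z,4R,6R,7S,8S)-10-acetoxy-7-[(1Z)-1-iodoprop-1-en-2-yl]-2,6-dimethyl-8-{[(2Z)-2-methylbut-2-enoyl]oxy}-4-[(phenylamino)oxy]dec-2-enoate, via alpha-aminoxy aldehyde 19 (not isolated)
Conditions: L-proline (0.3 equiv), PhNO (slow addition), MeCN, −20 °C; then (PhO)2P(O)CH(Me)CO2Et/NaH, THF, −78 → 0 °C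
Reagents that add atoms: nitrosobenzene, O=Nc1ccccc1; ethyl 2-(diphenoxyphosphoryl)propanoate, CCOC(=O)C(C)P(=O)(Oc1ccccc1)Oc1ccccc1
Why: Proline-catalysed α-aminoxylation through the anti enamine with hydrogen-bond delivery of nitrosobenzene sets C8 as R under catalyst control, and a Z-selective Horner–Wadsworth–Emmons olefination with the diaryl phosphonate in the same flask places the ester cis to C8.

**Step 13**
Reactants: 20 the Z-enoate
Product: 22 (3S,4S,5R)-1-acetoxy-4-[(1Z)-1-iodoprop-1-en-2-yl]-5-methyl-6-[(2R)-4-methyl-5-oxo-2,5-dihydrofuran-2-yl]hexan-3-yl (2Z)-2-methylbut-2-enoate, via hydroxy enoate 21 (not isolated)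
Conditions: Zn dust, AcOH/THF (1:1), 0 → 25 °C
Reagents that add atoms: none
Why: Reductive N–O cleavage with zinc in acetic acid frees the C8 hydroxyl, which lactonises onto the cis-disposed ester under the acidic conditions to give the α-methyl butenolide without touching C8.

**Step 14**
Reactants: 22 the Z-iodoalkene butenolide
Product: 23 (1S)-3-acetoxy-1-[(3aR,6S,7R,8aR)-5,7-dimethyl-3-methylidene-2-oxo-3,3a,6,7,8,8a-hexahydro-2H-cyclohepta[b]furan-6-yl]propyl (2Z)-2-methylbut-2-enoate (target)
Conditions: Pd(OAc)2 (10 mol %), PPh3 (25 mol %), Ag2CO3 (2 equiv), MeCN, 70 °C, 0.005 M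
Reagents that add atoms: none
Why: Zerovalent palladium inserts into the C6–I bond with retention of the Z geometry, the alkenylpalladium adds syn across C7=C11 of the butenolide, and the tertiary C11–Pd intermediate loses a hydrogen from the C13 methyl, the only β-hydrogen it can reach syn because H7 is held anti in the five-membered ring; Ag2CO3 removes iodide and takes up HI so that palladium hydride does not re-add and move the new double bonds. The closest known reaction type is the intramolecular Mizoroki–Heck cyclisation of an alkenyl iodide onto an α,β-unsaturated ester or lactone with β′-hydride elimination to an exocyclic alkene. The seven-membered carbocycle closes in the 7-exo-trig mode (C6 onto C7, C11 outside the new ring), which leaves the Z-trisubstituted C5=C6 alkene inside the ring. The new stereocenter C7 is controlled by C8: the tether leaves C8 on one face of the planar butenolide and can deliver C6 only to that face, which gives the cis ring fusion (7R with 8R). The step needs attack at the β-carbon C7 and not at C11 (favoured by the polarisation of the unsaturated lactone and by the smaller ring), the butenolide and not the angelate as acceptor (the all-carbon tether should win over an ester tether that would have to turn s-trans to close a seven-membered lactone), and no epimerisation at C8 (mild insoluble base, high dilution).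

**Compound list**

1 | (R)-citronellic acid, (3R)-3,7-dimethyloct-6-enoic acid | CC(C)=CCC[C@@H](C)CC(=O)O | starting material
2 | (R)-4-benzyl-1,3-oxazolidin-2-one | O=C1N[C@H](Cc2ccccc2)CO1 | starting material
3 | (3R)-3,7-dimethyloct-6-enoic pivalic anhydride (not isolated) | CC(C)=CCC[C@@H](C)CC(=O)OC(=O)C(C)(C)C | intermediate
4 | (4R)-4-benzyl-3-[(3R)-3,7-dimethyloct-6-enoyl]-1,3-oxazolidin-2-one | CC(C)=CCC[C@@H](C)CC(=O)N1[C@H](Cc2ccccc2)COC1=O | intermediate
5 | 3-[(tert-butyldimethylsilyl)oxy]propanal | O=CCCO[Si](C)(C)C(C)(C)C | starting material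
6 | dibutylboron Z-enolate of 4 (not isolated) | CC(C)=CCC[C@@H](C)/C=C(\OB(CCCC)CCCC)N1[C@H](Cc2ccccc2)COC1=O | intermediate
7 | (4R)-4-benzyl-3-[(2R,3S)-5-[(tert-butyldimethylsilyl)oxy]-3-hydroxy-2-[(2R)-6-methylhept-5-en-2-yl]pentanoyl]-1,3-oxazolidin-2-one | CC(C)=CCC[C@@H](C)[C@@H](C(=O)N1[C@H](Cc2ccccc2)COC1=O)[C@@H](O)CCO[Si](C)(C)C(C)(C)C | intermediate
8 | (2R,3S)-5-[(tert-butyldimethylsilyl)oxy]-3-hydroxy-N-methoxy-N-methyl-2-[(2R)-6-methylhept-5-en-2-yl]pentanamide | CC(C)=CCC[C@@H](C)[C@@H](C(=O)N(C)OC)[C@@H](O)CCO[Si](C)(C)C(C)(C)C | intermediate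
9 | (3R,4S)-6-[(tert-butyldimethylsilyl)oxy]-4-hydroxy-3-[(2R)-6-methylhept-5-en-2-yl]hexan-2-one | CC(C)=CCC[C@@H](C)[C@@H](C(C)=O)[C@@H](O)CCO[Si](C)(C)C(C)(C)C | intermediate
10 | (3R,4S)-6-[(tert-butyldimethylsilyl)oxy]-4-{[dimethyl(vinyl)silyl]oxy}-3-[(2R)-6-methylhept-5-en-2-yl]hexan-2-one | CC(C)=CCC[C@@H](C)[C@@H](C(C)=O)[C@@H](O[Si](C)(C)C=C)CCO[Si](C)(C)C(C)(C)C | intermediate
11 | tert-butyl({(3S,4S,5R)-3-{[dimethyl(vinyl)silyl]oxy}-5,9-dimethyl-4-(prop-1-en-2-yl)dec-8-en-1-yl}oxy)dimethylsilane | CC(C)=CCC[C@@H](C)[C@@H](C(C)=C)[C@@H](O[Si](C)(C)C=C)CCO[Si](C)(C)C(C)(C)C | intermediate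
12 | (5S,6S)-6-{2-[(tert-butyldimethylsilyl)oxy]ethyl}-2,2,4-trimethyl-5-[(2R)-6-methylhept-5-en-2-yl]-5,6-dihydro-2H-1,2-oxasiline | CC(C)=CCC[C@@H](C)[C@H]1C(C)=C[Si](C)(C)O[C@H]1CCO[Si](C)(C)C(C)(C)C | intermediate
13 | Z-iodoalkene of 14 carrying a dimethyl(1,1,1,3,3,3-hexafluoropropan-2-yloxy)silyl ether on the C2 oxygen and the tert-butyldimethylsilyl ether on the C4 oxygen (not isolated) | CC(C)=CCC[C@@H](C)[C@@H](/C(C)=C\I)[C@@H](O[Si](C)(C)OC(C(F)(F)F)C(F)(F)F)CCO[Si](C)(C)C(C)(C)C | intermediate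
14 | (3S,4S,5R)-4-[(1Z)-1-iodoprop-1-en-2-yl]-5,9-dimethyldec-8-ene-1,3-diol | CC(C)=CCC[C@@H](C)[C@@H](/C(C)=C\I)[C@@H](O)CCO | intermediate
15 | (3S,4S,5R)-3-hydroxy-4-[(1Z)-1-iodoprop-1-en-2-yl]-5,9-dimethyldec-8-en-1-yl acetate | CC(C)=CCC[C@@H](C)[C@@H](/C(C)=C\I)[C@@H](O)CCOC(C)=O | intermediate
16 | (3S,4S,5R)-1-acetoxy-4-[(1Z)-1-iodoprop-1-en-2-yl]-5,9-dimethyldec-8-en-3-yl (2Z)-2-methylbut-2-enoate | CC(C)=CCC[C@@H](C)[C@@H](/C(C)=C\I)[C@@H](OC(=O)/C(C)=C\C)CCOC(C)=O | intermediate
17 | 8,9-diol of 16, (3S,4S,5R)-1-acetoxy-8,9-dihydroxy-4-[(1Z)-1-iodoprop-1-en-2-yl]-5,9-dimethyldecan-3-yl (2Z)-2-methylbut-2-enoate, both C8 epimers (not isolated) | CC(C)(O)C(O)CC[C@@H](C)[C@@H](/C(C)=C\I)[C@@H](OC(=O)/C(C)=C\C)CCOC(C)=O | intermediate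
18 | (3S,4S,5R)-1-acetoxy-4-[(1Z)-1-iodoprop-1-en-2-yl]-5-methyl-8-oxooctan-3-yl (2Z)-2-methylbut-2-enoate | O=CCC[C@@H](C)[C@@H](/C(C)=C\I)[C@@H](OC(=O)/C(C)=C\C)CCOC(C)=O | intermediate
19 | (3S,4S,5R,7R)-1-acetoxy-4-[(1Z)-1-iodoprop-1-en-2-yl]-5-methyl-8-oxo-7-[(phenylamino)oxy]octan-3-yl (2Z)-2-methylbut-2-enoate (not isolated) | O=C[C@H](ONc1ccccc1)C[C@@H](C)[C@@H](/C(C)=C\I)[C@@H](OC(=O)/C(C)=C\C)CCOC(C)=O | intermediate
20 | ethyl (2Z,4R,6R,7S,8S)-10-acetoxy-7-[(1Z)-1-iodoprop-1-en-2-yl]-2,6-dimethyl-8-{[(2Z)-2-methylbut-2-enoyl]oxy}-4-[(phenylamino)oxy]dec-2-enoate | CCOC(=O)/C(C)=C\[C@H](ONc1ccccc1)C[C@@H](C)[C@@H](/C(C)=C\I)[C@@H](OC(=O)/C(C)=C\C)CCOC(C)=O | intermediate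
21 | 4-hydroxy analogue of 20, ethyl (2Z,4R,6R,7S,8S)-10-acetoxy-4-hydroxy-7-[(1Z)-1-iodoprop-1-en-2-yl]-2,6-dimethyl-8-{[(2Z)-2-methylbut-2-enoyl]oxy}dec-2-enoate (not isolated) | CCOC(=O)/C(C)=C\[C@H](O)C[C@@H](C)[C@@H](/C(C)=C\I)[C@@H](OC(=O)/C(C)=C\C)CCOC(C)=O | intermediate
22 | (3S,4S,5R)-1-acetoxy-4-[(1Z)-1-iodoprop-1-en-2-yl]-5-methyl-6-[(2R)-4-methyl-5-oxo-2,5-dihydrofuran-2-yl]hexan-3-yl (2Z)-2-methylbut-2-enoate | O=C1O[C@H](C[C@@H](C)[C@@H](/C(C)=C\I)[C@@H](OC(=O)/C(C)=C\C)CCOC(C)=O)C=C1C | intermediate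
23 | (1S)-3-acetoxy-1-[(3aR,6S,7R,8aR)-5,7-dimethyl-3-methylidene-2-oxo-3,3a,6,7,8,8a-hexahydro-2H-cyclohepta[b]furan-6-yl]propyl (2Z)-2-methylbut-2-enoate | C=C1C(=O)O[C@@H]2C[C@@H](C)[C@H]([C@H](CCOC(C)=O)OC(=O)/C(C)=C\C)C(C)=C[C@H]12 | target

**Step count and risks**

Total step count: 14. Longest linear sequence: 14 steps (from 1).

Steps most likely to fail:

1. Step 14. The 7-exo carbopalladation of the trisubstituted butenolide alkene may be slow, so that loss of iodine or intermolecular coupling takes over. Palladium hydride may re-add and move the exocyclic double bond into the ring. The base may epimerise the butenolide γ-carbon C8 before ring closure. Fallback (radical addition–fragmentation in place of palladium insertion and hydride loss): it sets out from 18. The aminoxylation of step 12 is run as before, but the olefination uses ethyl 2-(diphenoxyphosphoryl)-3-(tributylstannyl)propanoate F1 (from ethyl (diphenoxyphosphoryl)acetate, NaH and Bu3SnCH2I). This should give the stannylmethyl enoate F2 with the ester cis to C8. N–O cleavage with Zn and NH4Cl in aqueous ethanol (acetic acid is avoided to spare the allylstannane), then warming, should give the 3-[(tributylstannyl)methyl]butenolide F3. Heating F3 in dilute benzene with AIBN and a little Bu3SnSnBu3 should start a chain: the tributyltin radical abstracts iodine, the alkenyl radical (which inverts freely, so alkene geometry does not matter) closes the seven-membered ring at C7 on the face held by the tether, and the C11 radical expels the tributyltin radical to leave the exo-methylene group. The fallback comes back to the route at 23.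

2. Step 8. Electrophilic iodine may engage the electron-rich prenyl alkene, ipso-substitution at the alkoxysilane may be slow, and the alkene geometry may erode. Fallback (remove the competing alkene before the electrophilic step): it sets out from 12. Johnson–Lemieux cleavage as in step 11, which should leave the hindered ring alkenylsilane alone, gives the siloxane aldehyde F4. Iododesilylation and HF·pyridine as in step 8 then meet no second alkene and give the iodo diol aldehyde F5. Acetylation as in step 9 gives the acetate aldehyde F6, and angeloylation as in step 10 comes back to the route at 18.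

3. Step 12. The α-aminoxy aldehyde may enolise under the basic olefination, which erodes C8, and the olefination may be incompletely Z-selective (the E isomer cannot lactonise). Fallback (butenolide by ring-closing metathesis in place of Z-olefination and lactonisation): it sets out from 18. After the same aminoxylation, non-basic Takai methylenation (CH2I2, Zn, Ti(Oi-Pr)4, THF) gives the allylic aminoxy compound F7. Zn/AcOH gives the allylic alcohol F8, and methacryloyl chloride with Et3N in CH2Cl2 at 0 °C gives the methacrylate F9. Ring-closing metathesis with the second-generation Grubbs catalyst in CH2Cl2 at 40 °C closes the α-methyl butenolide and comes back to the route at 22.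

**Further compounds**

F1 | step 14 | ethyl 2-(diphenoxyphosphoryl)-3-(tributylstannyl)propanoate | CCCC[Sn](CCCC)(CCCC)CC(C(=O)OCC)P(=O)(Oc1ccccc1)Oc1ccccc1
F2 | step 14 | analogue of 20 with a (tributylstannyl)methyl group in place of the C2 methyl of the enoate, ester cis to the aminoxy-bearing carbon | CCOC(=O)/C(C[Sn](CCCC)(CCCC)CCCC)=C\[C@H](ONc1ccccc1)C[C@@H](C)[C@@H](/C(C)=C\I)[C@@H](OC(=O)/C(C)=C\C)CCOC(C)=O
F3 | step 14 | analogue of 22 with a (tributylstannyl)methyl group in place of the butenolide methyl | O=C1O[C@H](C[C@@H](C)[C@@H](/C(C)=C\I)[C@@H](OC(=O)/C(C)=C\C)CCOC(C)=O)C=C1C[Sn](CCCC)(CCCC)CCCC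
F4 | step 8 | (4R)-4-[(5S,6S)-6-{2-[(tert-butyldimethylsilyl)oxy]ethyl}-2,2,4-trimethyl-5,6-dihydro-2H-1,2-oxasilin-5-yl]pentanal | O=CCC[C@@H](C)[C@H]1C(C)=C[Si](C)(C)O[C@H]1CCO[Si](C)(C)C(C)(C)C
F5 | step 8 | (4R,5S,6S)-6,8-dihydroxy-5-[(1Z)-1-iodoprop-1-en-2-yl]-4-methyloctanal | O=CCC[C@@H](C)[C@@H](/C(C)=C\I)[C@@H](O)CCO
F6 | step 8 | (3S,4S,5R)-3-hydroxy-4-[(1Z)-1-iodoprop-1-en-2-yl]-5-methyl-8-oxooctyl acetate | O=CCC[C@@H](C)[C@@H](/C(C)=C\I)[C@@H](O)CCOC(C)=O
F7 | step 12 | (3S,4S,5R,7R)-1-acetoxy-4-[(1Z)-1-iodoprop-1-en-2-yl]-5-methyl-7-[(phenylamino)oxy]non-8-en-3-yl (2Z)-2-methylbut-2-enoate | C=C[C@H](ONc1ccccc1)C[C@@H](C)[C@@H](/C(C)=C\I)[C@@H](OC(=O)/C(C)=C\C)CCOC(C)=O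
F8 | step 12 | (3S,4S,5R,7R)-1-acetoxy-7-hydroxy-4-[(1Z)-1-iodoprop-1-en-2-yl]-5-methylnon-8-en-3-yl (2Z)-2-methylbut-2-enoate | C=C[C@H](O)C[C@@H](C)[C@@H](/C(C)=C\I)[C@@H](OC(=O)/C(C)=C\C)CCOC(C)=O
F9 | step 12 | methacrylate (2-methylprop-2-enoate) ester of F8 at the allylic hydroxyl | C=C[C@H](OC(=O)C(C)=C)C[C@@H](C)[C@@H](/C(C)=C\I)[C@@H](OC(=O)/C(C)=C\C)CCOC(C)=O
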